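## The problem

Target 11 is a 4-aryl-1-tetralone. Ring A (C1–C4, C4a, C8a) is a cyclohexanone fused to the catechol ring B (C4a–C8a, OH at C7 and C8). C4 carries a naphthalene through C1' (ring C = C1'–C4', ring D = C5'–C8'), with OH at C4' (para to C1') and OMe at C8' (peri to C1').

- **Stereochemistry.** There is one stereocentre, C4 (R). It is a diarylmethine with no neighbouring stereocentre or heteroatom to relay from, so a catalyst must set it and every later step must leave it alone.
- **The C4–C1' bond.** It lies in the peri bay of the C8' methoxy group, which makes the naphthyl a poor partner for cross-coupling or conjugate arylation.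
- **The oxygen pattern of ring B.** It runs against Friedel–Crafts logic. C8a, which bears the carbonyl, is wedged between C4a and O8, whereas an acylium ion would close at the open position para to O8.
- **Aromatisation.** Any intermediate with ring A closed, the C1 ketone in place and a leaving group, cation or quinone methide at C4 can lose a C3 proton and enolise to a flat 4-aryl-1-naphthol. This loss is irreversible.
- **Sensitive groups.** The free catechol and naphthol oxidise easily. The C8' methyl ether must survive whatever unmasks the three phenols.
- **The enabling feature.** C1–C2–C3–C4 holds an acceptor and a donor site in a 1,4-relation. C1 is a carbonyl carbon, and C4 is benzylic to C1', whose para carbon C4' bears oxygen, so a C2–C4 bond would be the polarised bond of a donor–acceptor cyclopropane. In ring B, C4a is para to O7, and C8, the only other position ortho to the acyl group, is blocked by O8.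

## Retrosynthesis

**11 ⇒ 10.** The O–H bonds at O4', O7 and O8 are replaced by O–benzyl bonds. Methyl ethers on ring B would have to be told apart from the C8' methyl ether at the end. Three benzyl groups fall in one neutral step that does not touch C4. The forward reaction must spare the aryl ketone.

**10 ⇒ 9.** The C4–C4a bond is cut, which leaves the open-chain secondary benzylic cation 9.
- The neighbouring cut C1–C8a has the wrong regiochemistry, and the cut C4–C1' meets the peri hindrance.
- With C1 already bonded to C8a, the 2,3-dioxygenated benzoyl group has only one free ortho position, and that position is para to O7.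
- The cation exists only while ring A is open, so loss of a C3 proton is reversible and cannot lead to a naphthol.
- Cation 9 is planar and achiral. The forward reaction must close one of its faces selectively, which a chiral counteranion is asked to do.

**9 ⇒ 8.** C2 is joined to C4, which turns the cation and its enol into the racemic donor–acceptor cyclopropane 8, an isomer of 10. A halide or alcohol at C4 would be too labile next to so electron-rich a naphthalene and would release a by-product. The cyclopropane is storable, opens only when the ketone is protonated, and sets nothing free. Its own two stereocentres need no control, because both are erased on opening.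

**8 ⇒ 7.** The C2–C3 and C3–C4 bonds are cut, so that C3 leaves as a methylene group and the (E)-enone 7 remains. In 7 the carbons C2 and C4 of the target are directly double-bonded. Methylene transfer from a sulfur ylide to an aryl enone is routine, and the precursor is flat and achiral.

**7 ⇒ 4 + 6.** The C2=C4 double bond is cut by a retro-aldol condensation. This is the convergent step and splits the molecule into one aromatic aldehyde and one aromatic methyl ketone of similar size. Only 6 can enolise and only 4 can accept.

**4 ⇒ 3 ⇒ 2 ⇒ 1.** The congested C4–C1' bond is traced back to a formylation of the C2h-symmetric diether 1. There a small electrophile enters para to one methoxy group and peri to the other, and symmetry allows only one such product. The formyl group then tells the two methoxy groups apart. O4' becomes part of a vinylogous ester, while O8' is not conjugated with the carbonyl. Selective loss of the O4' methyl group (3) and benzylation (4) follow.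

**6 ⇒ 5.** The two O–benzyl bonds are cut. Compound 5 already carries the acyl carbon C1 next to O8 and O7, so the contra-Friedel–Crafts pattern is bought and not made.

## Roads not taken

**Alternative 1:** cut C1–C8a (the obvious route).
- Acid A1 would come from a rhodium-catalysed asymmetric conjugate arylation followed by one-carbon homologation. The forward key step is its intramolecular Friedel–Crafts acylation.
- The acylium ion closes at the open position para to O8 and gives the 6,7-dioxygenated isomer A2. The wanted carbon C8a is the most crowded and least activated site, and C2' of the naphthalene is a further competitor.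
- A blocking group or a halogen handle would add steps, and the asymmetric arylation has to bring a peri-hindered aryl group onto the stereocentre.
- The chosen plan has C1 on C8a from the start and closes the other ring bond.

**Alternative 2:** cut C4–H and the C1 oxygen.
- Iodide A4, after halogen–lithium exchange, is added to tetralone A3. Dehydration gives dihydronaphthalene A5, asymmetric hydrogenation gives tetralin A6, and a benzylic oxidation installs C1=O.
- The hydrogenation concerns a very hindered trisubstituted diaryl olefin.
- The final oxidation must take the C1 methylene in preference to the doubly benzylic C4–H, which is para to O7 and more easily ionised. It must do so in the presence of an alkoxynaphthalene that is itself oxidised.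
- The chosen plan never changes the oxidation level after the stereocentre is set.

**Alternative 3:** cut C4–C1'.
- The forward key step is a nickel-catalysed enantioconvergent reductive coupling of the racemic benzylic bromide A7 with iodide A4.
- Such couplings tolerate ortho substituents on the aryl partner poorly, and A4 is flanked by a ring fusion and a peri methoxy group.
- A7 loses HBr and enolises to a naphthol, and its 7,8-dioxygenated tetralone core has itself to be built against the Friedel–Crafts preference.
- A Friedel–Crafts variant of the same cut adds an ortho/para question on ring C.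
- The chosen plan makes this bond first, by formylation, when it is not yet hindered.

Key step: step 7

Assumption: the sense of induction of the acid in step 7 cannot be derived from precedent; the first run shows which antipode delivers (4R)-10, and the route is written for that one.

## Steps

Step 1
Reactants: 1 1,5-dimethoxynaphthalene
Product: 2 4,8-dimethoxynaphthalene-1-carbaldehyde
Conditions: POCl3, DMF, toluene, 0 → 90 °C; then H2O
Reagents that add atoms: N,N-dimethylformamide, CN(C)C=O; water, O
Why: Vilsmeier–Haack formylation; 1 is C2h-symmetric, so attack para to either methoxy group gives the same aldehyde, and the small electrophile tolerates the peri methoxy group. The later C4–C1' bond of 11 is made here, before it becomes hindered.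

Step 2
Reactants: 2 4,8-dimethoxynaphthalene-1-carbaldehyde
Product: 3 4-hydroxy-8-methoxynaphthalene-1-carbaldehyde
Conditions: NaSEt, DMF, 100 °C; then aq HCl
Reagents that add atoms: none
Why: SN2 O-demethylation by a soft thiolate; the C4 methoxy group is conjugated with the formyl group (a vinylogous methyl ester), so its aryloxide is the better leaving group. C8 is not conjugated with C1, and its methyl group sits shielded in the peri bay.

Step 3
Reactants: 3 4-hydroxy-8-methoxynaphthalene-1-carbaldehyde
Product: 4 4-(benzyloxy)-8-methoxynaphthalene-1-carbaldehyde
Conditions: BnBr, K2CO3, DMF, rt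
Reagents that add atoms: benzyl bromide, BrCc1ccccc1
Why: Williamson ether synthesis on an acidic, unhindered naphthol; the ether restores the electrophilicity of the aldehyde, which the free naphtholate would quench in step 5.

Step 4
Reactants: 5 1-(2,3-dihydroxyphenyl)ethan-1-one
Product: 6 1-[2,3-bis(benzyloxy)phenyl]ethan-1-one
Conditions: BnBr, K2CO3, DMF, 60 °C
Reagents that add atoms: benzyl bromide, BrCc1ccccc1
Why: Double Williamson ether synthesis; warming is needed for the hydroxyl group that is hydrogen-bonded to the acetyl oxygen.

Step 5
Reactants: 4 4-(benzyloxy)-8-methoxynaphthalene-1-carbaldehyde; 6 1-[2,3-bis(benzyloxy)phenyl]ethan-1-one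
Product: 7 (E)-1-[2,3-bis(benzyloxy)phenyl]-3-[4-(benzyloxy)-8-methoxynaphthalen-1-yl]prop-2-en-1-one
Conditions: KOH, EtOH, rt → 50 °C
Reagents that add atoms: none
Why: Claisen–Schmidt condensation; only 6 can enolise and only 4 can accept, and the E1cB loss of water gives the conjugated (E)-enone. Benzyl and methyl ethers are inert to the base.

Step 6
Reactants: 7 (E)-1-[2,3-bis(benzyloxy)phenyl]-3-[4-(benzyloxy)-8-methoxynaphthalen-1-yl]prop-2-en-1-one
Product: 8 rac-[2,3-bis(benzyloxy)phenyl]{(1R*,2R*)-2-[4-(benzyloxy)-8-methoxynaphthalen-1-yl]cyclopropyl}methanone (trans)
Conditions: Me3S(O)I, NaH, DMSO, rt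
Reagents that add atoms: trimethylsulfoxonium iodide, C[S+](C)(C)=O.[I-]
Why: Corey–Chaykovsky cyclopropanation; the stabilised sulfoxonium ylide adds in conjugate fashion, and the enolate closes 3-exo-tet after bond rotation to the trans ring. The two new stereocentres are formed racemic on purpose, since step 7 erases them.

Step 7
Reactants: 8 rac-[2,3-bis(benzyloxy)phenyl]{(1R*,2R*)-2-[4-(benzyloxy)-8-methoxynaphthalen-1-yl]cyclopropyl}methanone
Product: 10 (4R)-7,8-bis(benzyloxy)-4-[4-(benzyloxy)-8-methoxynaphthalen-1-yl]-3,4-dihydronaphthalen-1(2H)-one, via benzylic cation 9 (not isolated)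
Conditions: IDPi (BINOL-derived imidodiphosphorimidate acid, 3,3'-Ar = 3,5-(CF3)2C6H3, N-SO2CF3 core; 5 mol %; enantiomer as required for the 4R product), CHCl3, 0.005 M, −20 °C → rt
Reagents that add atoms: none
Why: Proposed new method: the confined strong acid protonates the C1 carbonyl oxygen of 8, the polarised C2–C4 bond of the donor–acceptor cyclopropane breaks heterolytically, and after ketonisation the planar secondary benzylic cation 9, stabilised through C1'–C4' by the para benzyloxy oxygen, is left paired with the chiral imidodiphosphorimidate anion. Both enantiomers of 8 open to this one achiral cation, rotation about C3–C4 is much faster than ring closure, and the side equilibria (re-closure at C2, closure through the carbonyl oxygen, loss of a C3 proton) all lead back to 9, so the configuration of 8 is erased and the step is stereoconvergent under Curtin–Hammett control. Ring A closes by attack of C4a of ring B on C4, an intramolecular Friedel–Crafts alkylation that is 6-exo-trig with respect to the quinoid C4=C1' bond of 9, and loss of the C4a proton to the anion returns the acid, so the whole step is an isomerisation without by-product. The closest known reaction types are the SnCl4-promoted cyclisation of aryl 2-arylcyclopropyl ketones to racemic 4-aryl-1-tetralones and the counteranion-directed asymmetric SN1 reactions of racemic precursors of secondary benzylic cations catalysed by the same class of acids; their combination, and an acyl-substituted arene as the nucleophile in the asymmetric manifold, are new. The only new stereocentre, C4, is controlled by the chiral anion, which leaves one face of 9 open to C4a; the C8' methoxy group helps, since it allows only the rotamer of 9 in which C4–H points into the peri bay, so that a single cation geometry has to be recognised. Site selectivity comes from the substrate: of the two positions ortho to the acyl group C8 carries oxygen, and the free one, C4a, is para to O7. Chemoselectivity is needed against alkylation of the naphthalene of a second molecule and is sought through high dilution and the narrow catalyst pocket. Aromatisation cannot intervene because the cation exists only while ring A is open, and 10 is not ionised at C4 by the catalyst.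

Step 8
Reactants: 10 (4R)-7,8-bis(benzyloxy)-4-[4-(benzyloxy)-8-methoxynaphthalen-1-yl]-3,4-dihydronaphthalen-1(2H)-one
Product: 11 (4R)-7,8-dihydroxy-4-(4-hydroxy-8-methoxynaphthalen-1-yl)-3,4-dihydronaphthalen-1(2H)-one
Conditions: H2 (1 atm), Pd/C, EtOAc–EtOH, rt, air excluded on work-up
Reagents that add atoms: none
Why: Hydrogenolysis of three aryl benzyl ethers under neutral conditions; the methyl ether, the C4–H bond and its configuration are untouched. The ketone becomes deactivated as soon as the C8 hydroxyl group is free to hydrogen-bond to it.

## Compound list

1 | 1,5-dimethoxynaphthalene | COc1cccc2c(OC)cccc12 | starting material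
2 | 4,8-dimethoxynaphthalene-1-carbaldehyde | COc1cccc2c(OC)ccc(C=O)c12 | intermediate
3 | 4-hydroxy-8-methoxynaphthalene-1-carbaldehyde | COc1cccc2c(O)ccc(C=O)c12 | intermediate
4 | 4-(benzyloxy)-8-methoxynaphthalene-1-carbaldehyde | COc1cccc2c(OCc3ccccc3)ccc(C=O)c12 | intermediate
5 | 1-(2,3-dihydroxyphenyl)ethan-1-one | CC(=O)c1cccc(O)c1O | starting material
6 | 1-[2,3-bis(benzyloxy)phenyl]ethan-1-one | CC(=O)c1cccc(OCc2ccccc2)c1OCc1ccccc1 | intermediate
7 | (E)-1-[2,3-bis(benzyloxy)phenyl]-3-[4-(benzyloxy)-8-methoxynaphthalen-1-yl]prop-2-en-1-one | COc1cccc2c(OCc3ccccc3)ccc(/C=C/C(=O)c3cccc(OCc4ccccc4)c3OCc3ccccc3)c12 | intermediate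
8 | rac-[2,3-bis(benzyloxy)phenyl]{(1R*,2R*)-2-[4-(benzyloxy)-8-methoxynaphthalen-1-yl]cyclopropyl}methanone (trans, racemic, one enantiomer drawn) | COc1cccc2c(OCc3ccccc3)ccc([C@@H]3C[C@H]3C(=O)c3cccc(OCc4ccccc4)c3OCc3ccccc3)c12 | intermediate
9 | 4-[2,3-bis(benzyloxy)phenyl]-1-[4-(benzyloxy)-8-methoxynaphthalen-1-yl]-4-oxobutan-1-ylium (ion pair with the catalyst anion, not isolated) | COc1cccc2c(OCc3ccccc3)ccc([CH+]CCC(=O)c3cccc(OCc4ccccc4)c3OCc3ccccc3)c12 | intermediate
10 | (4R)-7,8-bis(benzyloxy)-4-[4-(benzyloxy)-8-methoxynaphthalen-1-yl]-3,4-dihydronaphthalen-1(2H)-one | COc1cccc2c(OCc3ccccc3)ccc([C@H]3CCC(=O)c4c3ccc(OCc3ccccc3)c4OCc3ccccc3)c12 | intermediate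
11 | (4R)-7,8-dihydroxy-4-(4-hydroxy-8-methoxynaphthalen-1-yl)-3,4-dihydronaphthalen-1(2H)-one | COc1cccc2c(O)ccc([C@H]3CCC(=O)c4c3ccc(O)c4O)c12 | target

## Step count and least certain steps

Total step count: 8. Longest linear sequence: 7 steps (1, 2, 3, 5, 6, 7, 8).

**Step 7 (key step, proposed new method).** Three things are most likely to go wrong.
- Facial discrimination may be poor, because ring B offers the anion no hydrogen-bond handle.
- Bimolecular Friedel–Crafts alkylation and oligomerisation may compete, because ring B is deactivated by its acyl group and is a weaker nucleophile than the alkoxynaphthalene of a second molecule.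
- The peri methyl group may be lost after participation of the C8' oxygen at the cationic centre.

The fallback sets out from 8 and uses known chemistry. SnCl4 in CH2Cl2–MeNO2 at 0 °C would give the racemic tetralone F1. Reduction of F1 with BH3·SMe2 and (S)-Me-CBS oxazaborolidine should deliver hydride to the same carbonyl face of both enantiomers. It would give the (1R,4R)-tetralol F2 and the (1R,4S)-tetralol F3, which are diastereomers and separable on silica. Oxidation of F2 with Dess–Martin periodinane comes back to the route at 10. At most half of the material is used, but each operation has close precedent on 4-aryl-1-tetralones.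

**Step 2.** Cleavage of the peri methoxy group may compete, driven by relief of strain and cation chelation between O8 and the formyl oxygen. Reversible thiolate addition to the aldehyde may also slow the reaction.

The fallback sets out from 2 and differentiates the two oxygens by hydrogen bonding. BBr3 in CH2Cl2 would remove both methyl groups to give 4,8-dihydroxynaphthalene-1-carbaldehyde F4. One equivalent of BnBr with KHCO3 in DMF should alkylate only the acidic O4–H, since O8–H is locked in a hydrogen bond to the peri formyl group. This would give 4-(benzyloxy)-8-hydroxynaphthalene-1-carbaldehyde F5. MeI and K2CO3 then come back to the route at 4.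

**Step 6.** Conjugate addition may be sluggish, because the beta carbon of 7 is electron-rich and flanked by the peri-substituted naphthyl group. Carbonyl attack or retro-aldol cleavage could then take over.

The fallback sets out from 4 and 6 and builds the ring by carbene transfer.
- Wittig methylenation of 4 with Ph3P=CH2 would give 1-(benzyloxy)-4-ethenyl-5-methoxynaphthalene F6.
- Trifluoroacetylation of 6 (LiHMDS, CF3CO2CH2CF3) would give 1-[2,3-bis(benzyloxy)phenyl]-4,4,4-trifluorobutane-1,3-dione F7.
- Detrifluoroacetylative diazo transfer on F7 (MsN3, Et3N, H2O, MeCN) would give 1-[2,3-bis(benzyloxy)phenyl]-2-diazoethan-1-one F8.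
- Rh2(OAc)4-catalysed cyclopropanation of F6 with F8 comes back to the route at 8. It is accompanied by the cis cyclopropane F9, which need not be removed because step 7 erases the configuration of the ring.

**Step 8.** The benzylic ketone may be over-reduced before the chelating C8 hydroxyl group is liberated. The last, hindered benzyl ether may cleave slowly, and the product may oxidise in air during isolation.

The fallback sets out from 10 and comes back at 11. It replaces hydrogenolysis by Lewis-acid debenzylation with a cation scavenger (BCl3, pentamethylbenzene, CH2Cl2, −78 °C). This cleaves aryl benzyl ethers while unassisted aryl methyl ethers stay intact, and it involves no reducing agent.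

## Further compounds

F1 | step 7 | rac-7,8-bis(benzyloxy)-4-[4-(benzyloxy)-8-methoxynaphthalen-1-yl]-3,4-dihydronaphthalen-1(2H)-one | COc1cccc2c(OCc3ccccc3)ccc(C3CCC(=O)c4c3ccc(OCc3ccccc3)c4OCc3ccccc3)c12
F2 | step 7 | (1R,4R)-7,8-bis(benzyloxy)-4-[4-(benzyloxy)-8-methoxynaphthalen-1-yl]-1,2,3,4-tetrahydronaphthalen-1-ol | COc1cccc2c(OCc3ccccc3)ccc([C@H]3CC[C@@H](O)c4c3ccc(OCc3ccccc3)c4OCc3ccccc3)c12
F3 | step 7 | (1R,4S)-7,8-bis(benzyloxy)-4-[4-(benzyloxy)-8-methoxynaphthalen-1-yl]-1,2,3,4-tetrahydronaphthalen-1-ol | COc1cccc2c(OCc3ccccc3)ccc([C@@H]3CC[C@@H](O)c4c3ccc(OCc3ccccc3)c4OCc3ccccc3)c12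
F4 | step 2 | 4,8-dihydroxynaphthalene-1-carbaldehyde | O=Cc1ccc(O)c2cccc(O)c12
F5 | step 2 | 4-(benzyloxy)-8-hydroxynaphthalene-1-carbaldehyde | O=Cc1ccc(OCc2ccccc2)c2cccc(O)c12
F6 | step 6 | 1-(benzyloxy)-4-ethenyl-5-methoxynaphthalene | COc1cccc2c(OCc3ccccc3)ccc(C=C)c12
F7 | step 6 | 1-[2,3-bis(benzyloxy)phenyl]-4,4,4-trifluorobutane-1,3-dione | O=C(CC(=O)C(F)(F)F)c1cccc(OCc2ccccc2)c1OCc1ccccc1
F8 | step 6 | 1-[2,3-bis(benzyloxy)phenyl]-2-diazoethan-1-one | [N-]=[N+]=CC(=O)c1cccc(OCc2ccccc2)c1OCc1ccccc1
F9 | step 6 | rac-[2,3-bis(benzyloxy)phenyl]{(1R*,2S*)-2-[4-(benzyloxy)-8-methoxynaphthalen-1-yl]cyclopropyl}methanone (cis, racemic, one enantiomer drawn) | COc1cccc2c(OCc3ccccc3)ccc([C@H]3C[C@H]3C(=O)c3cccc(OCc4ccccc4)c3OCc3ccccc3)c12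
F0 | step 8 | none | none
A1 | alternative 1 | (4S)-4-[3,4-bis(benzyloxy)phenyl]-4-[4-(benzyloxy)-8-methoxynaphthalen-1-yl]butanoic acid | COc1cccc2c(OCc3ccccc3)ccc([C@@H](CCC(=O)O)c3ccc(OCc4ccccc4)c(OCc4ccccc4)c3)c12
A2 | alternative 1 | (4R)-6,7-bis(benzyloxy)-4-[4-(benzyloxy)-8-methoxynaphthalen-1-yl]-3,4-dihydronaphthalen-1(2H)-one | COc1cccc2c(OCc3ccccc3)ccc([C@H]3CCC(=O)c4cc(OCc5ccccc5)c(OCc5ccccc5)cc43)c12
A3 | alternative 2 | 5,6-bis(benzyloxy)-3,4-dihydronaphthalen-1(2H)-one | O=C1CCCc2c1ccc(OCc1ccccc1)c2OCc1ccccc1
A4 | alternative 2 | 1-(benzyloxy)-4-iodo-5-methoxynaphthalene | COc1cccc2c(OCc3ccccc3)ccc(I)c12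
A5 | alternative 2 | 1-(benzyloxy)-4-[5,6-bis(benzyloxy)-3,4-dihydronaphthalen-1-yl]-5-methoxynaphthalene | COc1cccc2c(OCc3ccccc3)ccc(C3=CCCc4c3ccc(OCc3ccccc3)c4OCc3ccccc3)c12
A6 | alternative 2 | (1S)-5,6-bis(benzyloxy)-1-[4-(benzyloxy)-8-methoxynaphthalen-1-yl]-1,2,3,4-tetrahydronaphthalene | COc1cccc2c(OCc3ccccc3)ccc([C@H]3CCCc4c3ccc(OCc3ccccc3)c4OCc3ccccc3)c12
A7 | alternative 3 | rac-7,8-bis(benzyloxy)-4-bromo-3,4-dihydronaphthalen-1(2H)-one | O=C1CCC(Br)c2ccc(OCc3ccccc3)c(OCc3ccccc3)c12
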